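The target is meso. A mirror plane runs through O1 and the midpoint of C3–C4 of the tetrahydrofuran ring, so both aryl–C2/C5 bonds are the same bond. Everything rests on cutting these bonds back to carboxyl groups. The key step is a two-directional, twofold decarboxylative arylation. A meso tetrahydrofuran-2,5-dicarboxylic acid and two syringyl bromide units are joined in one flask, and C2 and C5 are set trans to the cis C3/C4 substituents. The precursor, with methyl esters as latent hydroxymethyl groups, comes from oxidative cleavage of the exo furan–maleic anhydride cycloadduct, whose exo geometry already encodes the trans,cis,trans pattern. One hydride reduction then finishes.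

Key step: step 4

Remark on the chemistry: the SMILES reads as (2S,3R,4S,5R). Both aryl groups lie on one face and both hydroxymethyl groups on the other (2,3-trans, 3,4-cis, 4,5-trans). The compound is achiral, so only relative configuration has to be controlled. Ring numbering O1, C2, C3, C4, C5 is used throughout. Compounds 2 and 8 are racemic and are drawn as one enantiomer.

Step 1
Reactants: 1 exo-7-oxabicyclo[2.2.1]hept-5-ene-2,3-dicarboxylic anhydride
Product: 3 dimethyl exo,exo-7-oxabicyclo[2.2.1]hept-5-ene-2,3-dicarboxylate (meso), via half-ester 2 (not isolated)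
Conditions: MeOH, conc. HCl (cat.), reflux
Reagents that add atoms: methanol (CO)
Why: Acid-catalysed anhydride methanolysis followed by Fischer esterification of the half-ester touches no stereocentre, so the exo,exo geometry of the Diels–Alder adduct is kept, and refluxing methanol stays below the onset of cycloreversion.

Step 2
Reactants: 3 dimethyl exo,exo-7-oxabicyclo[2.2.1]hept-5-ene-2,3-dicarboxylate
Product: 5 (2S,3S,4R,5R)-3,4-bis(methoxycarbonyl)tetrahydrofuran-2,5-dicarboxylic acid (meso), via dialdehyde 4 (not isolated)
Conditions: RuCl3·xH2O (2 mol %), NaIO4 (4.2 equiv), MeCN/EtOAc/H2O, 0 °C to rt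
Reagents that add atoms: sodium periodate ([Na+].[O-]I(=O)(=O)=O); water (O)
Why: RuO4-catalysed oxidative cleavage of the strained cis-disubstituted alkene turns the two-carbon bridge into two carboxyl groups without touching any C–H stereocentre, so these groups end up cis to each other on C2 and C5 and trans to the exo esters on C3 and C4.

Step 3
Reactants: 6 4-bromo-2,6-dimethoxyphenol
Product: 7 4-bromo-2,6-dimethoxyphenyl pivalate
Conditions: PivCl, Et3N, DMAP (cat.), CH2Cl2, 0 °C to rt
Reagents that add atoms: pivaloyl chloride (CC(C)(C)C(=O)Cl)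
Why: DMAP-catalysed O-acylation masks the oxidisable phenol with a hindered ester that resists carboxylate and hydrogencarbonate in step 4, lowers the electron density at the C–Br carbon, and falls to the same hydride that reduces the methyl esters.

Step 4
Reactants: 5 (2S,3S,4R,5R)-3,4-bis(methoxycarbonyl)tetrahydrofuran-2,5-dicarboxylic acid; 7 4-bromo-2,6-dimethoxyphenyl pivalate (3 equiv)
Product: 9 dimethyl (2S,3S,4R,5R)-2,5-bis[3,5-dimethoxy-4-(pivaloyloxy)phenyl]tetrahydrofuran-3,4-dicarboxylate (meso), via monoaryl acid 8 (not isolated)
Conditions: Ir[dF(CF3)ppy]2(dtbbpy)PF6 (2 mol %), NiCl2·dme (20 mol %), dtbbpy (20 mol %), Cs2CO3 (2.0 equiv), degassed DMF, 450 nm LEDs, rt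
Reagents that add atoms: none
Why: Twofold metallaphotoredox decarboxylative arylation, the reaction type known for tetrahydrofuran-2-carboxylic and furanosyl acids: the photoexcited iridium complex oxidises a caesium carboxylate of 5, loss of CO2 leaves the α-oxy radical at C2, this radical is captured by the aryl nickel bromide formed from 7 and zerovalent nickel, and reductive elimination from trivalent nickel makes the aryl–C2 bond, after which monovalent nickel is reduced back by the reduced photocatalyst. The same cycle then runs on the remaining carboxylate of 8, so that the second syringyl unit is joined to C5 of the already arylated ring in the same flask. No ring is closed, because the tetrahydrofuran ring is carried over intact from the cycloadduct. Both carboxyl-bearing stereocentres are erased at the radical stage and rewritten under substrate control: the cis ester groups on C3 and C4 shield the lower face, so bond formation takes place on the upper face and gives the 2,3-trans and 4,5-trans (hence 2,5-cis) arrangement, and the two enantiomers of 8 converge on meso 9. The step needs cross-coupling to win over hydrogen abstraction by the radical, which an excess of 7 and its mildly electron-poor C–Br carbon (para acyloxy and two meta methoxy groups) secure through fast oxidative addition. It also needs the enolisable centres C3 and C4 to stay put, which is secured by using only as much Cs2CO3 as forms the dicarboxylate, so that hydrogencarbonate is the strongest base left.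

Step 5
Reactants: 9 dimethyl (2S,3S,4R,5R)-2,5-bis[3,5-dimethoxy-4-(pivaloyloxy)phenyl]tetrahydrofuran-3,4-dicarboxylate
Product: 10 (2S,3R,4S,5R)-2,5-bis(4-hydroxy-3,5-dimethoxyphenyl)-3,4-bis(hydroxymethyl)tetrahydrofuran (target, meso)
Conditions: LiAlH4 (5 equiv), THF, 0 °C to rt; aq. potassium sodium tartrate, then aq. NH4Cl to about pH 7
Reagents that add atoms: none
Why: Global LiAlH4 ester reduction converts both methyl esters into hydroxymethyl groups and cleaves both aryl pivalates in the same flask, and because hydride addition to the esters is faster than their enolisation no stereocentre is formed, broken or epimerised.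

Compound list
1 | exo-7-oxabicyclo[2.2.1]hept-5-ene-2,3-dicarboxylic anhydride, (3aR,4S,7R,7aS), meso | C1=C[C@H]2O[C@@H]1[C@@H]3C(=O)OC(=O)[C@H]23 | starting material
2 | exo,exo-3-(methoxycarbonyl)-7-oxabicyclo[2.2.1]hept-5-ene-2-carboxylic acid (half-ester, racemic, not isolated) | C1=C[C@H]2O[C@@H]1[C@H](C(=O)O)[C@@H]2C(=O)OC | intermediate
3 | dimethyl exo,exo-7-oxabicyclo[2.2.1]hept-5-ene-2,3-dicarboxylate, meso | C1=C[C@H]2O[C@@H]1[C@H](C(=O)OC)[C@@H]2C(=O)OC | intermediate
4 | dimethyl (2S,3S,4R,5R)-2,5-diformyltetrahydrofuran-3,4-dicarboxylate, meso (not isolated) | O=C[C@H]1O[C@@H](C=O)[C@H](C(=O)OC)[C@@H]1C(=O)OC | intermediate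
5 | (2S,3S,4R,5R)-3,4-bis(methoxycarbonyl)tetrahydrofuran-2,5-dicarboxylic acid, meso, 2,3-trans, 3,4-cis, 4,5-trans | OC(=O)[C@H]1O[C@@H](C(=O)O)[C@H](C(=O)OC)[C@@H]1C(=O)OC | intermediate
6 | 4-bromo-2,6-dimethoxyphenol | COc1cc(Br)cc(OC)c1O | starting material
7 | 4-bromo-2,6-dimethoxyphenyl pivalate | COc1cc(Br)cc(OC)c1OC(=O)C(C)(C)C | intermediate
8 | rel-(2R,3R,4S,5S)-5-[3,5-dimethoxy-4-(pivaloyloxy)phenyl]-3,4-bis(methoxycarbonyl)tetrahydrofuran-2-carboxylic acid (racemic, not isolated) | COc1cc([C@H]2O[C@@H](C(=O)O)[C@H](C(=O)OC)[C@@H]2C(=O)OC)cc(OC)c1OC(=O)C(C)(C)C | intermediate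
9 | dimethyl (2S,3S,4R,5R)-2,5-bis[3,5-dimethoxy-4-(pivaloyloxy)phenyl]tetrahydrofuran-3,4-dicarboxylate, meso | COc1cc([C@H]2O[C@@H](c3cc(OC)c(OC(=O)C(C)(C)C)c(OC)c3)[C@H](C(=O)OC)[C@@H]2C(=O)OC)cc(OC)c1OC(=O)C(C)(C)C | intermediate
10 | (2S,3R,4S,5R)-2,5-bis(4-hydroxy-3,5-dimethoxyphenyl)-3,4-bis(hydroxymethyl)tetrahydrofuran, meso | COc1cc([C@H]2O[C@@H](c3cc(OC)c(O)c(OC)c3)[C@H](CO)[C@@H]2CO)cc(OC)c1O | target

Total step count: 5. Longest linear sequence: 4 (steps 1, 2, 4, 5).

Steps most likely to fail

Step 4.
- What may go wrong: hydrogen abstraction by the α-oxy radical (protodecarboxylation) may outpace capture by nickel, above all at the second carboxylate.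
- What may go wrong: once C2 carries an aryl group, the C5 radical may open the ring by β-scission.
- What may go wrong: facial selectivity may be incomplete.
- Fallback: the radicals are generated by reduction instead of oxidation, and the aryl partner becomes a nucleophile, with neither light nor base. The fallback sets out from 5 and 7. Diacid 5 is activated with N-hydroxyphthalimide and N,N'-diisopropylcarbodiimide to give the bis(N-hydroxyphthalimide) ester F1. Bromide 7 is converted by magnesium insertion in the presence of LiCl and ZnCl2 into [3,5-dimethoxy-4-(pivaloyloxy)phenyl]zinc chloride F2. The two are joined by decarboxylative Negishi arylation (NiCl2·dme, dtbbpy, THF/DMF, rt), with the same substrate control of the new centres. The fallback comes back to the route at 9.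

Step 5.
- What may go wrong: once the phenoxides are unmasked in the presence of hydride, the ring oxygen may be expelled from C2 or C5 (quinone methide formation). Hydride capture would then open the ring reductively.
- What may go wrong: the β-alkoxy esters may enolise before reduction, which would cause epimerisation or retro-oxa-Michael opening.
- Fallback: the phenols stay masked through the reduction and are freed under neutral conditions. The fallback sets out from 6 and 5. Phenol 6 is benzylated (BnBr, K2CO3, acetone) to give 2-(benzyloxy)-5-bromo-1,3-dimethoxybenzene F3. Twofold coupling of F3 with 5 as in step 4 gives the bis(benzyl ether) diester F4. LiAlH4 reduction gives the bis(benzyl ether) diol F5. Hydrogenolysis of the two aryl benzyl ethers (H2, Pd/C, EtOAc/MeOH, rt) comes back to the route at 10.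

Step 2.
- What may go wrong: over-oxidation may occur at the ether C–H positions.
- What may go wrong: the very polar diacid may be lost to the aqueous iodate phase on isolation.
- Fallback: the cleavage is staged through organic-soluble intermediates. The fallback sets out from 3. Upjohn dihydroxylation (OsO4 cat., N-methylmorpholine N-oxide, acetone/H2O) on the exo face gives the exo,exo-diol F6. Glycol cleavage with NaIO4 gives dialdehyde 4, now isolated. Pinnick oxidation (NaClO2, NaH2PO4, 2-methyl-2-butene, t-BuOH/H2O) comes back to the route at 5.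

Further compounds
F1 | step 4 | 3,4-dimethyl 2,5-bis(1,3-dioxoisoindolin-2-yl) (2S,3S,4R,5R)-tetrahydrofuran-2,3,4,5-tetracarboxylate, meso | O=C(ON1C(=O)c2ccccc2C1=O)[C@H]3O[C@@H](C(=O)ON4C(=O)c5ccccc5C4=O)[C@H](C(=O)OC)[C@@H]3C(=O)OC
F2 | step 4 | [3,5-dimethoxy-4-(pivaloyloxy)phenyl]zinc chloride | COc1cc([Zn]Cl)cc(OC)c1OC(=O)C(C)(C)C
F3 | step 5 | 2-(benzyloxy)-5-bromo-1,3-dimethoxybenzene | COc1cc(Br)cc(OC)c1OCc1ccccc1
F4 | step 5 | dimethyl (2S,3S,4R,5R)-2,5-bis[4-(benzyloxy)-3,5-dimethoxyphenyl]tetrahydrofuran-3,4-dicarboxylate, meso | COc1cc([C@H]2O[C@@H](c3cc(OC)c(OCc4ccccc4)c(OC)c3)[C@H](C(=O)OC)[C@@H]2C(=O)OC)cc(OC)c1OCc1ccccc1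
F5 | step 5 | (2S,3R,4S,5R)-2,5-bis[4-(benzyloxy)-3,5-dimethoxyphenyl]-3,4-bis(hydroxymethyl)tetrahydrofuran, meso | COc1cc([C@H]2O[C@@H](c3cc(OC)c(OCc4ccccc4)c(OC)c3)[C@H](CO)[C@@H]2CO)cc(OC)c1OCc1ccccc1
F6 | step 2 | dimethyl 5-exo,6-exo-dihydroxy-7-oxabicyclo[2.2.1]heptane-2-exo,3-exo-dicarboxylate, meso | O[C@H]1[C@@H](O)[C@H]2O[C@@H]1[C@H](C(=O)OC)[C@@H]2C(=O)OC
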